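The data come from a simulation with made-up constants; scatter was added.

**Late times.** Late in a run, each new target or side product costs one second reagent and removes one unit of what I call the unfinished charge, c(starting material) + c(intermediate). The step of partner with starting material moves material inside that sum. So the unfinished charge and c(second reagent) fall together, a fixed gap apart once the protic impurity has quenched its share. If the rate is k × c(unfinished) × c(second reagent), the integral is simple: ln[c(unfinished)/c(second reagent)] climbs by k × gap each day.

| flask | starting material | partner | second reagent | protic impurity | remark | time |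
|---|---|---|---|---|---|---|
| autumn | 0.12 M | 0.50 M | 0.25 M | 5 mM | run made earlier |  |
| summer | 0.50 M | 0.50 M | 0.25 M | 5 mM | run made earlier |  |
| dusk | 0.25 M | 0.50 M | 0.25 M | 2.5 mM | run made earlier |  |
| flask | 0.25 M | 0.500 M | 0.250 M | 5.00 mM |  | 3.0 d |

| run | time / d | target / % | side product / % |
|---|---|---|---|
| autumn | 0.250 | 12.6 | 42.5 |
| autumn | 0.333 | 15.7 | 48.6 |
| autumn | 0.500 | 19.2 | 57.2 |
| autumn | 0.833 | 22.1 | 66.5 |
| autumn | 1.25 | 23.9 | 70.7 |
| autumn | 2.08 | 24.1 | 74.3 |
| autumn | 3.00 | 24.5 | 75.0 |
| summer | 0.250 | 8.2 | 29.6 |
| summer | 0.333 | 8.9 | 33.0 |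
| summer | 0.500 | 10.4 | 35.4 |
| summer | 0.833 | 11.3 | 37.1 |
| summer | 1.25 | 12.1 | 36.6 |
| summer | 2.08 | 11.8 | 36.8 |
| summer | 3.00 | 11.6 | 36.6 |
| dusk | 0.250 | 11.6 | 37.9 |
| dusk | 0.417 | 14.6 | 46.5 |
| dusk | 0.833 | 20.3 | 56.9 |
| dusk | 1.67 | 23.1 | 63.6 |
| dusk | 3.00 | 24.3 | 67.3 |

(readings scatter by 0.3 percentage points)

- concentration of target at 3.0 d, in M
- concentration of side product at 3.0 d, in M
- concentration of starting material at 3.0 d, in M
- concentration of partner at 3.0 d, in M

**Reading k.** The dusk run ends with 0.0210 M unfinished and a gap of 2.50 mM. This gives the effective late constant, the one k that carries the unfinished charge through the run, 15.6 M⁻¹ d⁻¹, as a reading.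

**The ladder.** I assumed the quench came first. The summer run shows its cost: target plus side product reach 0.241 M, against 0.245 M of unquenched second reagent, the limiting reagent there. Next comes the first halving of the unfinished charge, about 0.257 d in this flask. Slower is the time set by the gap of this flask, 5.00 mM: about 12.8 d, longer than 3.0 d, so I expected this flask to be still creeping at the end.

**My reckoning.** For this flask at 3.0 d, the integral gives 0.0223 M unfinished, hence 0.228 M of target plus side product.

**The forecast.** It said target 0.0605 M, side product 0.166 M, starting material 0.022 M and partner 0.035 M, noting that the extra impurity against the dusk run “removes a little second reagent”.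

**The result.** The flask gave target 0.0610 M, side product 0.167 M, starting material 0.0182 M and partner 0.00278 M, so 0.0218 M stood unfinished.

    2 partner → homo dimer (k = 1.50 M⁻¹ h⁻¹)
    starting material + partner → intermediate (k = 0.410 M⁻¹ h⁻¹)
    starting material + second reagent → side product (k = 0.570 M⁻¹ h⁻¹)
    second reagent + protic impurity → quenched reagent (k = 2.30 M⁻¹ h⁻¹)
    second reagent + intermediate → target (k = 1.10 M⁻¹ h⁻¹)

At the start of this flask, dimerisation used partner 15 times as fast as the step to the intermediate did, while the half-life of starting material by the side-product step alone, the other concentrations as charged, was 0.20 d, short against 3.0 d. With 15.6 M⁻¹ d⁻¹, I reckoned 0.175 M unfinished for a neighbour charged with 0.42 M of starting material, and at 3.0 d that neighbour held 0.175 M of starting material plus intermediate.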